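## The problem

The target is a drimane: a trans-fused decalin in which ring A (C1–C5, C10) carries the C4 gem-dimethyl group and an equatorial 1β-acetate. Ring B (C5–C10) carries a 6α-acetate, the C7=C8 alkene with the C12 aldehyde on C8, and a fully substituted C9 bearing an α-hydroxyl and the C11 aldehyde, directly beside the quaternary C10. Five stereocentres (C1, C5, C6, C9, C10) must be set as one enantiomer. C5 and C10 define the ring fusion, and once they are fixed the axial 10β- and 4β-methyl groups screen the β face, so that hydride at C1 and oxygen at C6 and C9 can be expected to enter from the α face. C9 is the hard centre. It is tertiary and wedged between a quaternary carbon and an sp2 carbon, and a carbon nucleophile added to a C9 ketone would also come from the α face and leave the hydroxyl β, the wrong epimer. Hydride reduction of a C6 ketone would likewise give the 6β-alcohol. The 2-ene-1,4-dial with its α-hydroxy aldehyde, the allylic acetate and the tertiary allylic alcohol tolerate neither strong base, strong acid nor hydride. A free C11 hydroxyl beside a C12 aldehyde closes to a lactol, so both aldehydes must be unveiled together at the end. The feature that opens the structure is that the C6 and C9 oxygens are cis (both α) and 1,4 to each other across C7=C8. That is the pattern left when the 6,9-endoperoxide of a ring B 6,8-diene is reduced, and (R)-carvone supplies ring B with C5 in the correct absolute configuration.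

## Retrosynthesis

**23 ⇒ 22.** No skeletal bond is cut; the two aldehydes of target 23 are traced to the primary alcohols of triol 22. Oxidising both at once is preferred to any stepwise order, because a hydroxy aldehyde intermediate would cyclise to the lactol and end as the lactone. Triol 22 already holds both acetates and all five stereocentres. The forward reaction must leave the tertiary C9 hydroxyl and the acetates untouched.

**22 ⇒ 21 ⇒ 19.** The C11 oxygen is masked as a silyl ether (21), and the C12–O bond is cut back to the C12 methyl group of 19; the over-oxidised enal 20 lies on this path and is returned to 21. The methyl group comes with carvone at no cost, and it is the only allylic C–H on the disubstituted carbon of the alkene, so the site of oxidation is fixed by structure. Carrying an oxygenated C12 from the start would require a ring B building block that is not commercial. The forward step must make an alkene that is deactivated by two allylic oxygens undergo an ene reaction.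

**19 ⇒ 18 ⇒ 17.** Removing the C6 acetyl gives diol 18, whose secondary and tertiary hydroxyls need no protecting group to be told apart. Joining the two oxygens gives endoperoxide 17. The forward reduction must cleave only the O–O bond.

**17 ⇒ 15 + 16.** This is the key cut: the C6–O and C9–O bonds are broken together, giving the ring B 6,8-diene 15 and dioxygen 16. Against the neighbouring cuts (C9–C11 by carbonyl addition, C6–O by allylic oxidation and reduction) it has the decisive advantage that both oxygens arrive from the unhindered α face in one step, with the C7=C8 alkene left in place. Diene 15 has only three stereocentres (C1, C5, C10). The forward reaction needs α-face selectivity and cycloaddition in preference to the ene reaction.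

**15 ⇒ 14 ⇒ 12 + 13, and 12 ⇒ 11.** The silyl ether is removed (14) and the C9–C11 bond is cut, giving dienyl triflate 12 and (tributylstannyl)methanol 13. C11 is brought in as CH2OH and not as a carbonyl group so that the diene stays electron-rich for the photooxygenation. Triflate 12 comes from enone 11, which can lose a proton only at C6 because C10 is quaternary, so the diene is formed in one position only.

**11 ⇒ 10 ⇒ 9.** The C1 acetate is traced through alcohol 10 to the 1,9-dione 9. Placing the acetate this early avoids any later differentiation of C1 from the ring B hydroxyls. The forward reduction must select the saturated C1 ketone over the conjugated C9 ketone and deliver hydride from the α face.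

**9 ⇒ 8.** The C3–C4 bond of ring A is cut, giving the carvone-derived vinyl ketone 8. One radical cyclisation then forms ring A and the gem-dimethyl carbon and fixes the trans fusion from stereocentres already present.

**8 ⇒ 7 ⇒ 4 + 5, and 4 ⇒ 1 + 2.** The acryloyl group is taken back to the allylic alcohol 7, and the C1–C10 bond is cut to the enolate 6 of 6-methylcarvone 4 and acrolein 5. Compound 4 comes from (R)-carvone 1 and iodomethane 2 through dienolate 3. Introducing the methyl group first and the three-carbon unit second places the latter trans to the isopropenyl group, which is the relation the trans-decalin requires.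

## Roads not taken

**Alternative 1:** The cut is C3–C4, with ring B taken intact from carvone. In the forward direction Fe(acac)3 and PhSiH3 turn the isopropenyl group into the tertiary C4 radical, which closes ring A on the terminal carbon of a C10 vinyl ketone and gives the trans-fused enedione A1.
- Merits: the chiral pool supplies C5, the gem-dimethyl carbon is made without a cation, and the ring fusion follows from centres already set. As a ring A construction it is as good as anything available, and the chosen plan adopts it: A1 is compound 9, formed in step 4 from 8.
- Weak points: as a strategy on its own it stops where the difficulty begins. A1 has no C6 oxygen, no C11 and a ketone at C9. Adding a one-carbon nucleophile to that ketone would occur anti to the axial C10 methyl and give the 9β-hydroxy epimer. Allylic oxidation at C6 followed by reduction would give the 6β-alcohol.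
- Comparison: the chosen plan pays three steps (11 to 15) to convert the ketone into the silyloxymethyl diene, and in return sets both ring B oxygens correctly in one step.

**Alternative 2:** The cuts are C7–C8 and C8–C9. C8 is taken out of ring B, leaving a trans-fused five-membered ketone that already carries the C1 and C6 oxygens, used as its trimethylsilyl enol ether A2. Dibromocarbene (CHBr3, KOt-Bu) would cyclopropanate the C7=C9 enol ether, and opening with loss of bromide and the silyl group would give the ring-expanded 8-bromo-7-en-9-one A3.
- Merits: the enol ether can form in one direction only, and the C8 bromide is a handle through which C12 could be introduced by carbonylation at the aldehyde level. In this respect the road is better than the chosen one, which depends on a SeO2 oxidation of a deactivated alkene (step 13).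
- Weak points: A3 again presents C9 as a ketone, with the same wrong facial preference for C11. A2 is not a chiral-pool compound, and its three stereocentres, angular methyl and 6α-oxygen would need a synthesis of their own. Carbene addition beside quaternary C10 is sterically demanding. Two silyl ethers must later be exchanged for acetates.
- Comparison: against the better C12 handle, the chosen plan sets the stereospecific delivery of 6α-O and 9α-OH and a direct descent from carvone.

**Alternative 3:** The cuts are C4–C5 and C9–C10, which open both rings to the acyclic triene A4. This is a dimethyl 2-alkylmaleate whose chain carries the C6 silyloxy stereocentre, the (E)-C5=C10 alkene, the C1 dioxolane and a terminal isopropenyl group. Fe(acac)3 and PhSiH3 would generate the C4 radical, which closes ring A on C5; the C10 radical then closes ring B on C9 of the maleate. Both closures are 6-endo and give the diester A5.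
- Merits: two rings, two C–C bonds and four stereocentres in one step, and C11 and C12 present from the outset as ester carbons, so that neither a cross-coupling nor an allylic C–H oxidation is needed. In ring-forming economy this road is better than the chosen one.
- Weak points: one stereocentre (C6) must control four new ones through two successive radical additions. The second addition joins a tertiary C10 radical to a trisubstituted, doubly activated alkene and competes with simple reduction. A4 needs an enantioselective synthesis. A5 still lacks the C7=C8 alkene and the C9 hydroxyl, and needs both esters reduced, the C1 ketone unmasked and reduced, and the silyl ether exchanged.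
- Comparison: the chosen route builds the rings one at a time, but each ring B centre is set by a step with a predictable facial bias, and the C6–C9 oxidation pattern arrives in one operation.

Key step: step 10

## Route

Remark on the chemistry: drimane numbering is used for all bicyclic compounds, which are trans-fused with 5α-H and 10β-CH3. Compound 4 is carried as the mixture of epimers at the methyl-bearing carbon (major trans epimer drawn) and 7 as a mixture of carbinol epimers; both centres are erased or oxidised in the following step.

Step 1
Reactants: 1 (R)-carvone; 2 iodomethane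
Product: 4 (5R,6S)-2,6-dimethyl-5-(prop-1-en-2-yl)cyclohex-2-en-1-one (trans-6-methylcarvone; minor 6R epimer carried along), via carvone lithium dienolate 3 (not isolated)
Conditions: LDA, THF, −78 °C; MeI, −78 → 0 °C
Reagents that add atoms: iodomethane (2), CI
Why: Kinetic α′-deprotonation gives the cross-conjugated dienolate 3, and enolate C-alkylation installs the future C10 methyl group; the new centre is planarised again in step 2, so its configuration is irrelevant.

Step 2
Reactants: 4 trans-6-methylcarvone; 5 acrolein
Product: 7 (5S,6R)-6-(1-hydroxyprop-2-en-1-yl)-2,6-dimethyl-5-(prop-1-en-2-yl)cyclohex-2-en-1-one (mixture of carbinol epimers), via 6-methylcarvone lithium enolate 6 (not isolated)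
Conditions: LDA, THF, −78 °C; acrolein, −78 °C; AcOH quench at −78 °C
Reagents that add atoms: acrolein (5), C=CC=O
Why: Aldol addition of the tetrasubstituted lithium enolate 6 to the aldehyde carbon of acrolein; the electrophile should enter anti to the neighbouring isopropenyl group, which sets quaternary C10 with the methyl cis and the three-carbon chain trans to isopropenyl. The cold acidic quench guards against retro-aldol cleavage.

Step 3
Reactants: 7 allylic alcohol
Product: 8 (5S,6R)-2,6-dimethyl-6-(prop-2-enoyl)-5-(prop-1-en-2-yl)cyclohex-2-en-1-one
Conditions: Dess–Martin periodinane, CH2Cl2, 0 °C → rt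
Reagents that add atoms: none
Why: Dess–Martin oxidation of a secondary allylic alcohol under near-neutral conditions; the carbon between the two carbonyls is quaternary, so the vinyl ketone can neither enolise nor epimerise.

Step 4
Reactants: 8 vinyl ketone
Product: 9 11-nordrim-7-ene-1,9-dione
Conditions: Fe(acac)3 (30 mol %), PhSiH3, EtOH–(CH2OH)2, 60 °C, high dilution
Reagents that add atoms: none
Why: Metal-hydride hydrogen-atom transfer to the 1,1-disubstituted alkene gives the tertiary C4 radical, which adds 6-endo to the terminal carbon of the vinyl ketone (Giese-type reductive olefin coupling), forming C3–C4 and the gem-dimethyl carbon. C5 and C10 are already set, and their trans arrangement makes both new ring bonds equatorial on ring B, hence the trans-decalin.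

Step 5
Reactants: 9 enedione
Product: 10 1β-hydroxy-11-nordrim-7-en-9-one
Conditions: NaBH4, CH2Cl2–MeOH (1:1), −78 °C
Reagents that add atoms: none
Why: Borohydride reduces the saturated C1 ketone faster than the hindered, conjugated C9 carbonyl (chemoselective ketone-over-enone reduction). Axial attack from the α face, anti to the 10β-methyl, should give the equatorial 1β-alcohol.

Step 6
Reactants: 10 hydroxy enone
Product: 11 1β-acetoxy-11-nordrim-7-en-9-one
Conditions: Ac2O, pyridine, DMAP (cat.), CH2Cl2, rt
Reagents that add atoms: acetic anhydride, CC(=O)OC(C)=O
Why: DMAP-catalysed acylation of a secondary alcohol; β-elimination is impossible because C10 bears no hydrogen, and esterification removes the retro-aldol pathway.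

Step 7
Reactants: 11 acetoxy enone
Product: 12 1β-acetoxy-11-nordrima-6,8-dien-9-yl trifluoromethanesulfonate
Conditions: Tf2O, 2,6-di-tert-butyl-4-methylpyridine, CH2Cl2, 0 °C → rt
Reagents that add atoms: trifluoromethanesulfonic anhydride, O=S(=O)(OS(=O)(=O)C(F)(F)F)C(F)(F)F
Why: Electrophilic O-triflation of the enone followed by loss of a C6 proton gives the 2-triflyloxy-1,3-diene, the standard dienyl triflate synthesis from cyclic enones. C6 is the only position that can lose a proton, and the non-basic conditions leave the acetate alone.

Step 8
Reactants: 12 dienyl triflate; 13 (tributylstannyl)methanol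
Product: 14 1β-acetoxydrima-6,8-dien-11-ol
Conditions: Pd(PPh3)4 (10 mol %), LiCl, 1,4-dioxane, 100 °C
Reagents that add atoms: (tributylstannyl)methanol (13), OC[Sn](CCCC)(CCCC)CCCC
Why: Stille coupling of an alkenyl triflate with a hydroxymethylstannane, which transfers CH2OH in preference to butyl; chloride assists transmetalation at the palladium triflate stage, and the neutral conditions preserve the acetate.

Step 9
Reactants: 14 dienyl carbinol
Product: 15 1β-acetoxy-11-(tert-butyldimethylsilyloxy)drima-6,8-diene
Conditions: TBSCl, imidazole, CH2Cl2, 0 °C → rt
Reagents that add atoms: tert-butyldimethylsilyl chloride, CC(C)(C)[Si](C)(C)Cl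
Why: Silylation of a primary alcohol; the silyl ether keeps C11 apart from the hydroxyl to be acetylated at C6 and keeps the diene electron-rich.

Step 10
Reactants: 15 silyloxy diene; 16 dioxygen (as singlet oxygen)
Product: 17 1β-acetoxy-11-(tert-butyldimethylsilyloxy)-6α,9α-epidioxydrim-7-ene
Conditions: O2 (1 atm), rose bengal (cat.), visible light, CH2Cl2–MeOH (9:1), −30 °C
Reagents that add atoms: dioxygen (16), O=O
Why: Rose bengal sensitises dioxygen to its singlet state, which adds as a two-atom dienophile to the s-cis C6=C7–C8=C9 diene in a concerted suprafacial [4+2] cycloaddition; the closest known reaction type is the dye-sensitised photooxygenation of homoannular ring B dienes, as in the formation of ergosterol peroxide or of ascaridole. The one new ring, the six-membered 3,6-dihydro-1,2-dioxine C6–O–O–C9–C8=C7, is closed by cycloaddition with both C–O bonds formed in the same step, so that ring B becomes a 2,3-dioxabicyclo[2.2.2]octene. C6 and C9 are set together: suprafacial addition puts both oxygens on one face, and the substrate chooses the face, since the pseudo-axial 10β-methyl lies over the C9 terminus and the axial 4β-methyl over C6 while the α face offers only the C5 hydrogen; oxygen should therefore enter α and leave C11 and H6 β. The step needs π-facial selectivity and periselectivity (cycloaddition over the ene reaction at C8=C9 with the C12 or C11 hydrogens); a diene locked s-cis in a six-membered ring, electron-rich and carrying C11 as an ether, not a carbonyl, favours cycloaddition. Low temperature and the absence of base protect the peroxide from Kornblum–DeLaMare fragmentation at C6–H.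

Step 11
Reactants: 17 endoperoxide
Product: 18 1β-acetoxy-11-(tert-butyldimethylsilyloxy)drim-7-ene-6α,9α-diol
Conditions: thiourea, MeOH, rt
Reagents that add atoms: none
Why: Thiourea reduction of a bicyclic endoperoxide cleaves only the O–O bond and gives the cis-2-ene-1,4-diol with both C–O configurations retained; acetate and silyl ether are inert under these neutral conditions.

Step 12
Reactants: 18 diol
Product: 19 1β,6α-diacetoxy-11-(tert-butyldimethylsilyloxy)drim-7-en-9α-ol
Conditions: Ac2O, pyridine, DMAP (cat.), CH2Cl2, 0 °C → rt
Reagents that add atoms: acetic anhydride, CC(=O)OC(C)=O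
Why: Chemoselective acylation: the secondary 6α-hydroxyl is acetylated, while the tertiary 9α-hydroxyl beside quaternary C10 does not react under these conditions.

Step 13
Reactants: 19 diacetate
Product: 21 1β,6α-diacetoxy-11-(tert-butyldimethylsilyloxy)drim-7-ene-9α,12-diol, via 12-aldehyde 20 (not isolated)
Conditions: SeO2 (0.5 equiv), t-BuOOH, CH2Cl2, rt; then NaBH4, MeOH, 0 °C
Reagents that add atoms: selenium dioxide, O=[Se]=O; tert-butyl hydroperoxide (terminal oxidant), CC(C)(C)OO
Why: SeO2 allylic oxidation (ene reaction, then [2,3]-sigmatropic shift) at the only allylic C–H on the disubstituted alkene carbon, the C12 methyl, which lies trans to C6 as in the oxidation of prenyl acetate to its (E)-aldehyde. The portion over-oxidised to enal 20 is returned to the alcohol by borohydride, so the whole material converges on 21.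

Step 14
Reactants: 21 silyl ether
Product: 22 1β,6α-diacetoxydrim-7-ene-9α,11,12-triol
Conditions: HF·pyridine, pyridine, THF, 0 °C → rt
Reagents that add atoms: none
Why: Fluoride cleavage of a primary silyl ether; the buffered, non-basic reagent avoids migration of the 1β-acetyl group to the nearby C11 hydroxyl.

Step 15
Reactants: 22 triol
Product: 23 1β,6α-diacetoxy-9α-hydroxydrim-7-ene-11,12-dial
Conditions: (COCl)2, DMSO, CH2Cl2, −78 °C; 22; Et3N, −78 → −20 °C
Reagents that add atoms: none
Why: Swern oxidation: both primary hydroxyls are converted to alkoxysulfonium ions before the base is added, so the 1,4-diol goes to the dialdehyde without a hydroxy aldehyde that would close to the lactol and end as the lactone. The tertiary C9 alcohol cannot be oxidised and C9 has no proton to epimerise.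

## Compound list

1 | (R)-carvone, (5R)-2-methyl-5-(prop-1-en-2-yl)cyclohex-2-en-1-one | O=C1C(C)=CC[C@@H](C(C)=C)C1 | starting material
2 | iodomethane | CI | starting material
3 | lithium (3R)-6-methyl-3-(prop-1-en-2-yl)cyclohexa-1,5-dien-1-olate (kinetic dienolate of 1) | [Li+].[O-]C1=C[C@H](C(C)=C)CC=C1C | intermediate (not isolated)
4 | (5R,6S)-2,6-dimethyl-5-(prop-1-en-2-yl)cyclohex-2-en-1-one (trans-6-methylcarvone, major epimer) | O=C1C(C)=CC[C@@H](C(C)=C)[C@@H]1C | intermediate
5 | acrolein | C=CC=O | starting material
6 | lithium (3S)-2,6-dimethyl-3-(prop-1-en-2-yl)cyclohexa-1,5-dien-1-olate (enolate of 4) | [Li+].[O-]C1=C(C)[C@H](C(C)=C)CC=C1C | intermediate (not isolated)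
7 | (5S,6R)-6-(1-hydroxyprop-2-en-1-yl)-2,6-dimethyl-5-(prop-1-en-2-yl)cyclohex-2-en-1-one, carbinol epimers; methyl cis and side chain trans to isopropenyl | O=C1C(C)=CC[C@@H](C(C)=C)[C@]1(C)C(O)C=C | intermediate
8 | (5S,6R)-2,6-dimethyl-6-(prop-2-enoyl)-5-(prop-1-en-2-yl)cyclohex-2-en-1-one | O=C1C(C)=CC[C@@H](C(C)=C)[C@]1(C)C(=O)C=C | intermediate
9 | 11-nordrim-7-ene-1,9-dione (trans-fused, 5α-H, 10β-CH3) | C1C=C(C)C(=O)[C@@]2(C)C(=O)CCC(C)(C)[C@H]12 | intermediate
10 | 1β-hydroxy-11-nordrim-7-en-9-one | C1C=C(C)C(=O)[C@@]2(C)[C@H](O)CCC(C)(C)[C@H]12 | intermediate
11 | 1β-acetoxy-11-nordrim-7-en-9-one | C1C=C(C)C(=O)[C@@]2(C)[C@H](OC(C)=O)CCC(C)(C)[C@H]12 | intermediate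
12 | 1β-acetoxy-11-nordrima-6,8-dien-9-yl trifluoromethanesulfonate | C1=CC(C)=C(OS(=O)(=O)C(F)(F)F)[C@@]2(C)[C@H](OC(C)=O)CCC(C)(C)[C@H]12 | intermediate
13 | (tributylstannyl)methanol | OC[Sn](CCCC)(CCCC)CCCC | starting material
14 | 1β-acetoxydrima-6,8-dien-11-ol | C1=CC(C)=C(CO)[C@@]2(C)[C@H](OC(C)=O)CCC(C)(C)[C@H]12 | intermediate
15 | 1β-acetoxy-11-(tert-butyldimethylsilyloxy)drima-6,8-diene | C1=CC(C)=C(CO[Si](C)(C)C(C)(C)C)[C@@]2(C)[C@H](OC(C)=O)CCC(C)(C)[C@H]12 | intermediate
16 | dioxygen (used as singlet oxygen) | O=O | starting material
17 | 1β-acetoxy-11-(tert-butyldimethylsilyloxy)-6α,9α-epidioxydrim-7-ene | O3[C@H]1C=C(C)[C@](O3)(CO[Si](C)(C)C(C)(C)C)[C@@]2(C)[C@H](OC(C)=O)CCC(C)(C)[C@H]12 | intermediate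
18 | 1β-acetoxy-11-(tert-butyldimethylsilyloxy)drim-7-ene-6α,9α-diol | O[C@H]1C=C(C)[C@](O)(CO[Si](C)(C)C(C)(C)C)[C@@]2(C)[C@H](OC(C)=O)CCC(C)(C)[C@H]12 | intermediate
19 | 1β,6α-diacetoxy-11-(tert-butyldimethylsilyloxy)drim-7-en-9α-ol | CC(=O)O[C@H]1C=C(C)[C@](O)(CO[Si](C)(C)C(C)(C)C)[C@@]2(C)[C@H](OC(C)=O)CCC(C)(C)[C@H]12 | intermediate
20 | 1β,6α-diacetoxy-11-(tert-butyldimethylsilyloxy)-9α-hydroxydrim-7-en-12-al | CC(=O)O[C@H]1C=C(C=O)[C@](O)(CO[Si](C)(C)C(C)(C)C)[C@@]2(C)[C@H](OC(C)=O)CCC(C)(C)[C@H]12 | intermediate (not isolated)
21 | 1β,6α-diacetoxy-11-(tert-butyldimethylsilyloxy)drim-7-ene-9α,12-diol | CC(=O)O[C@H]1C=C(CO)[C@](O)(CO[Si](C)(C)C(C)(C)C)[C@@]2(C)[C@H](OC(C)=O)CCC(C)(C)[C@H]12 | intermediate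
22 | 1β,6α-diacetoxydrim-7-ene-9α,11,12-triol | CC(=O)O[C@H]1C=C(CO)[C@](O)(CO)[C@@]2(C)[C@H](OC(C)=O)CCC(C)(C)[C@H]12 | intermediate
23 | 1β,6α-diacetoxy-9α-hydroxydrim-7-ene-11,12-dial | CC(=O)O[C@H]1C=C(C=O)[C@](O)(C=O)[C@@]2(C)[C@H](OC(C)=O)CCC(C)(C)[C@H]12 | target

## Step count and uncertain steps

Total: 15 steps. Longest linear sequence: 15 steps from (R)-carvone 1; the route is fully linear.

**Step 10 (key step).** The most likely failure is loss of periselectivity: the ene reaction of singlet oxygen at the tetrasubstituted C8=C9 bond, with hydrogen taken from C12, may compete with cycloaddition because the C9 terminus is crowded. Incomplete α-face selectivity and base-induced fragmentation of the peroxide are lesser risks. The fallback sets out from 15 and comes back to the route at 19, building the same cis-1,4-dioxygen pattern in two polar steps. Dimethyldioxirane in acetone at −20 °C should epoxidise the more electron-rich tetrasubstituted C8=C9 bond from the α face to give 1β-acetoxy-11-(tert-butyldimethylsilyloxy)-8α,9α-epoxydrim-6-ene F1. Pd(PPh3)4 (zerovalent palladium) with acetic acid in THF should then ionise the allylic C8–O bond anti to the oxirane, and acetate should attack C6 anti to the metal. The net cis-1,4-addition leaves the hydroxyl on C9 and the acetate on C6, both α, which is 19.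

**Step 13.** The alkene is deactivated by two allylic oxygens and C7 is flanked by the acetate. The ene reaction with SeO2 may therefore be too slow, and prolonged exposure would invite ionisation of the tertiary allylic alcohol or loss of the silyl group. The fallback sets out from 19 and comes back at 20, replacing the ene reaction by radical substitution. Wohl–Ziegler bromination (N-bromosuccinimide, AIBN, PhCF3, 80 °C, K2CO3 as acid scavenger) should attack the exposed C12 methyl in preference to the shielded, acetoxy-deactivated C6–H, giving 12-bromo-1β,6α-diacetoxy-11-(tert-butyldimethylsilyloxy)drim-7-en-9α-ol F2. Oxidation of the bromide with N-methylmorpholine N-oxide in MeCN would give enal 20, which is reduced to 21 with NaBH4 as in the second operation of step 13.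

**Step 8.** Transmetalation at a tetrasubstituted alkenylpalladium centre beside quaternary C10 may be slow, so that reduction of the triflate or butyl transfer takes over. The fallback sets out from 12 and comes back at 14, bringing C11 in as carbon monoxide, which inserts readily even at hindered palladium. Reductive carbonylation (Pd(PPh3)4, CO at 1 atm, slow addition of Bu3SnH, THF, 50 °C) should give 1β-acetoxydrima-6,8-dien-11-al F3. 1,2-Reduction with NaBH4 and CeCl3·7H2O in MeOH at −40 °C would give 14 without touching the acetate.

**Step 2.** Conjugate addition of the hindered enolate to acrolein and oligomerisation of the aldehyde may compete with the aldol addition, and the congested aldolate may revert. The fallback sets out from 4 and comes back at 8, using an aldehyde that cannot act as a Michael acceptor and building the vinyl group afterwards. Enolate 6 and acetaldehyde should give (5S,6R)-6-(1-hydroxyethyl)-2,6-dimethyl-5-(prop-1-en-2-yl)cyclohex-2-en-1-one F4, and Dess–Martin oxidation (5S,6R)-6-acetyl-2,6-dimethyl-5-(prop-1-en-2-yl)cyclohex-2-en-1-one F5. The acetyl methyl is the only enolisable α-position, so LiHMDS followed by Eschenmoser's salt should give the Mannich base (5S,6R)-6-[3-(dimethylamino)propanoyl]-2,6-dimethyl-5-(prop-1-en-2-yl)cyclohex-2-en-1-one F6. Quaternisation with MeI and elimination with NaHCO3 would give 8.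

**Step 15.** If one hydroxyl is oxidised ahead of the other, the hydroxy aldehyde closes to the lactol and is carried on to the lactone. The tertiary alkoxysulfonium ion may also give a methylthiomethyl ether if the mixture warms. The fallback sets out from 19 and comes back at 23, and never has a 1,4-diol in hand. HF·pyridine should give 1β,6α-diacetoxydrim-7-ene-9α,11-diol F7. Parikh–Doering oxidation (SO3·pyridine, DMSO, i-Pr2NEt, 0 °C) would give 1β,6α-diacetoxy-9α-hydroxydrim-7-en-11-al F8. SeO2 in 1,4-dioxane at 80 °C would then oxidise the C12 methyl directly to the aldehyde, giving 23. This fallback depends on the same SeO2 ene reaction that is uncertain in step 13, on a still more deactivated alkene.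

## Further compounds

F1 | step 10 | 1β-acetoxy-11-(tert-butyldimethylsilyloxy)-8α,9α-epoxydrim-6-ene | C1=C[C@@]3(C)O[C@@]3(CO[Si](C)(C)C(C)(C)C)[C@@]2(C)[C@H](OC(C)=O)CCC(C)(C)[C@H]12
F2 | step 13 | 12-bromo-1β,6α-diacetoxy-11-(tert-butyldimethylsilyloxy)drim-7-en-9α-ol | CC(=O)O[C@H]1C=C(CBr)[C@](O)(CO[Si](C)(C)C(C)(C)C)[C@@]2(C)[C@H](OC(C)=O)CCC(C)(C)[C@H]12
F3 | step 8 | 1β-acetoxydrima-6,8-dien-11-al | C1=CC(C)=C(C=O)[C@@]2(C)[C@H](OC(C)=O)CCC(C)(C)[C@H]12
F4 | step 2 | (5S,6R)-6-(1-hydroxyethyl)-2,6-dimethyl-5-(prop-1-en-2-yl)cyclohex-2-en-1-one (carbinol epimers) | O=C1C(C)=CC[C@@H](C(C)=C)[C@]1(C)C(C)O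
F5 | step 2 | (5S,6R)-6-acetyl-2,6-dimethyl-5-(prop-1-en-2-yl)cyclohex-2-en-1-one | O=C1C(C)=CC[C@@H](C(C)=C)[C@]1(C)C(C)=O
F6 | step 2 | (5S,6R)-6-[3-(dimethylamino)propanoyl]-2,6-dimethyl-5-(prop-1-en-2-yl)cyclohex-2-en-1-one | O=C1C(C)=CC[C@@H](C(C)=C)[C@]1(C)C(=O)CCN(C)C
F7 | step 15 | 1β,6α-diacetoxydrim-7-ene-9α,11-diol | CC(=O)O[C@H]1C=C(C)[C@](O)(CO)[C@@]2(C)[C@H](OC(C)=O)CCC(C)(C)[C@H]12
F8 | step 15 | 1β,6α-diacetoxy-9α-hydroxydrim-7-en-11-al | CC(=O)O[C@H]1C=C(C)[C@](O)(C=O)[C@@]2(C)[C@H](OC(C)=O)CCC(C)(C)[C@H]12
A1 | alternative 1 | 11-nordrim-7-ene-1,9-dione (identical with 9) | C1C=C(C)C(=O)[C@@]2(C)C(=O)CCC(C)(C)[C@H]12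
A2 | alternative 2 | trimethylsilyl enol ether (C7=C9) of the trans-fused five-membered-ring ketone lacking C8, with 1β- and 6α-tert-butyldimethylsilyloxy groups | CC(C)(C)[Si](C)(C)O[C@H]1C=C(O[Si](C)(C)C)[C@@]2(C)[C@H](O[Si](C)(C)C(C)(C)C)CCC(C)(C)[C@H]12
A3 | alternative 2 | 8-bromo-1β,6α-bis(tert-butyldimethylsilyloxy)-11,12-dinordrim-7-en-9-one | CC(C)(C)[Si](C)(C)O[C@H]1C=C(Br)C(=O)[C@@]2(C)[C@H](O[Si](C)(C)C(C)(C)C)CCC(C)(C)[C@H]12
A4 | alternative 3 | acyclic triene: dimethyl 2-alkylmaleate with the 6-silyloxy stereocentre, (E)-C5=C10 alkene, C1 dioxolane and terminal isopropenyl group | C=C(C)CCC1(OCCO1)/C(C)=C/[C@@H](O[Si](C)(C)C(C)(C)C)C/C(C(=O)OC)=C/C(=O)OC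
A5 | alternative 3 | trans-decalin 11,12-dimethyl diester with 6α-tert-butyldimethylsilyloxy group and C1 dioxolane | CC(C)(C)[Si](C)(C)O[C@H]1C[C@@H](C(=O)OC)[C@H](C(=O)OC)[C@@]2(C)C3(OCCO3)CCC(C)(C)[C@H]12
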